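## Retrosynthetic overview

1. The only ring is closed last, by an intramolecular Claisen (Dieckmann-type) C-acylation of an open-chain 4-hydroxy-5,7-dioxo ester. This is the laboratory counterpart of the polyketide synthase closure of a fatty-acyl-primed chain to a 2-acylcyclohexane-1,3-dione.
2. That chain is built and cyclised in one flask from a C19 methyl ketone enolate and methyl (2R)-5-oxooxolane-2-carboxylate (double Claisen cascade). The lactone carbinol carbon becomes the ring CH(OH), so no hydroxylation, asymmetric step or protecting group is needed.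
3. The methyl ketone comes from an sp3–sp2 Negishi coupling of (6-oxoheptyl)zinc iodide with (1E,3E)-1-iodododeca-1,3-diene.
4. The coupling partners come in one step each from 1-methylcyclohexanol (alkoxy-radical ring scission) and (E)-undec-2-enal (Takai iodo-olefination).

Assumption: the target SMILES is one enol tautomer of (4R)-4-hydroxy-2-[(7E,9E)-octadeca-7,9-dienoyl]cyclohexane-1,3-dione; the tautomers interconvert freely, so the (R)-triketone is the target.

## Route

Step 1
Reactants: 1 1-methylcyclohexan-1-ol
Product: 3 7-iodoheptan-2-one, via 1-methylcyclohexyl hypoiodite 2 (not isolated)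
Conditions: PhI(OAc)2 (1.2 equiv), I2 (1.0 equiv), cyclohexane, hν (visible light), 40 °C
Reagents that add atoms: iodine, II
Why: Suárez hypoiodite fragmentation: O–I homolysis of 2 gives a tertiary alkoxy radical whose β-scission opens the ring (primary alkyl radical preferred over methyl loss), and the radical is capped by iodine; no stereocentre is involved.

Step 2
Reactants: 4 (2E)-undec-2-enal
Product: 5 (1E,3E)-1-iodododeca-1,3-diene
Conditions: CrCl2 (6 equiv), CHI3 (2 equiv), THF/1,4-dioxane 1:6, 0 → 23 °C, dark
Reagents that add atoms: iodoform, IC(I)I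
Why: Takai iodo-olefination: the gem-dichromium carbenoid adds only to the aldehyde carbonyl and anti elimination gives the new alkene E (expected about 8–10:1 in dioxane-rich solvent), while the existing E alkene is untouched.

Step 3
Reactants: 3 7-iodoheptan-2-one; 5 (1E,3E)-1-iodododeca-1,3-diene
Product: 7 (8E,10E)-nonadeca-8,10-dien-2-one, via (6-oxoheptyl)zinc iodide 6 (not isolated)
Conditions: 3 (1.3 equiv), Zn dust, LiCl, THF, 40 °C; then 5, Pd(PPh3)4 (3 mol %), THF, 23 °C
Reagents that add atoms: none
Why: Negishi sp3–sp2 cross-coupling: a primary alkylzinc iodide tolerates the remote ketone, and oxidative addition and reductive elimination at palladium retain both alkene geometries of the dienyl iodide.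

Step 4
Reactants: 8 (2R)-5-oxooxolane-2-carboxylic acid
Product: 10 methyl (2R)-5-oxooxolane-2-carboxylate, via potassium (2R)-5-oxooxolane-2-carboxylate 9 (not isolated)
Conditions: KHCO3 (1.2 equiv), MeI (1.5 equiv), DMF, 23 °C
Reagents that add atoms: iodomethane, CI
Why: SN2 O-methylation of the carboxylate under weakly basic conditions that neither open the lactone nor touch the α-stereocentre.

Step 5
Reactants: 7 (8E,10E)-nonadeca-8,10-dien-2-one; 10 methyl (2R)-5-oxooxolane-2-carboxylate
Product: 14 (6R)-3,6-dihydroxy-2-[(7E,9E)-octadeca-7,9-dienoyl]cyclohex-2-en-1-one, via lithium (8E,10E)-nonadeca-1,8,10-trien-2-olate 11 (not isolated), via (9E,11E)-1-[(2R)-5-oxooxolan-2-yl]icosa-9,11-diene-1,3-dione 12 (not isolated), via methyl (4R,13E,15E)-4-hydroxy-5,7-dioxotetracosa-13,15-dienoate 13 (not isolated)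
Conditions: 7 (2.1 equiv, excess recovered), LiN(i-Pr)2 (2.0 equiv), THF, −78 °C; then 10 (1.0 equiv), −78 → 0 °C; then KOt-Bu (1.1 equiv), 0 → 40 °C; 1 M HCl
Reagents that add atoms: none
Why: Proposed new method: the kinetic methyl enolate 11 undergoes a crossed Claisen condensation at the more electrophilic α-acyloxy ester carbonyl of 10 (closest known reactions: acylation of ketone lithium enolates by O-protected α-hydroxy esters without racemisation, and NaBH4 reduction of this lactone ester at the exocyclic ester); the second equivalent of 11 deprotonates diketone 12, the released methoxide opens the lactone to the 5,7-dioxo ester 13, and its diketonate carbon closes the ring by a Dieckmann-type C-acylation (closest known reaction: base cyclisation of 5,7-dioxo esters to 2-acylcyclohexane-1,3-diones), with all Claisen equilibria drained into the strongly acidic β-triketonate; first attack at the lactone carbonyl, or direct acyl transfer from the lactone of 12, gives the same product, and no new stereocentre is made because the (R) centre of 10 is never a reacting atom, keeps its CIP sense, and is shielded from deprotonation once its oxygen is an alkoxide.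

## Compound list

1 | 1-methylcyclohexan-1-ol | CC1(O)CCCCC1 | starting material
2 | 1-methylcyclohexyl hypoiodite | CC1(OI)CCCCC1 | intermediate
3 | 7-iodoheptan-2-one | CC(=O)CCCCCI | intermediate
4 | (2E)-undec-2-enal | CCCCCCCC/C=C/C=O | starting material
5 | (1E,3E)-1-iodododeca-1,3-diene | CCCCCCCC/C=C/C=C/I | intermediate
6 | (6-oxoheptyl)zinc iodide | CC(=O)CCCCC[Zn]I | intermediate
7 | (8E,10E)-nonadeca-8,10-dien-2-one | CCCCCCCC/C=C/C=C/CCCCCC(C)=O | intermediate
8 | (2R)-5-oxooxolane-2-carboxylic acid | OC(=O)[C@H]1CCC(=O)O1 | starting material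
9 | potassium (2R)-5-oxooxolane-2-carboxylate | [K+].[O-]C(=O)[C@H]1CCC(=O)O1 | intermediate
10 | methyl (2R)-5-oxooxolane-2-carboxylate | COC(=O)[C@H]1CCC(=O)O1 | intermediate
11 | lithium (8E,10E)-nonadeca-1,8,10-trien-2-olate | [Li+].[O-]C(=C)CCCCC/C=C/C=C/CCCCCCCC | intermediate
12 | (9E,11E)-1-[(2R)-5-oxooxolan-2-yl]icosa-9,11-diene-1,3-dione | CCCCCCCC/C=C/C=C/CCCCCC(=O)CC(=O)[C@H]1CCC(=O)O1 | intermediate
13 | methyl (4R,13E,15E)-4-hydroxy-5,7-dioxotetracosa-13,15-dienoate | CCCCCCCC/C=C/C=C/CCCCCC(=O)CC(=O)[C@H](O)CCC(=O)OC | intermediate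
14 | (6R)-3,6-dihydroxy-2-[(7E,9E)-octadeca-7,9-dienoyl]cyclohex-2-en-1-one | CCCCCCCC/C=C/C=C/CCCCCC(=O)C1=C(O)CC[C@@H](O)C1=O | target

## Step count and risks

Total step count: 5. Longest linear sequence: 3 steps (step 1 or step 2, then step 3, then step 5).

Steps most likely to fail:

- **Step 5 (double Claisen cascade).** The risks are proton transfer from the α-carbon of 10 to enolate 11 (loss of enantiopurity) and incomplete ring closure. The fallback separates the two Claisen events and runs the intermolecular one without base. It sets out from 7 and 8 and comes back at 12. Ketone 7 is converted (LiN(i-Pr)2, Me3SiCl, THF, −78 °C) into its kinetic silyl enol ether trimethyl{[(8E,10E)-nonadeca-1,8,10-trien-2-yl]oxy}silane F1. Acid 8 is converted ((COCl)2, cat. DMF, CH2Cl2) into (2R)-5-oxooxolane-2-carbonyl chloride F2. ZnCl2-promoted C-acylation of F1 by F2 (CH2Cl2/Et2O, 0 °C) gives lactone diketone 12, now isolated. It is closed to 14 by the KOt-Bu/THF stage of step 5, with one equivalent of MeOH added as the lactone-opening relay.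

- **Step 2 (Takai olefination).** The risk is a 1Z isomer that cannot be removed after coupling. The fallback fixes the geometry by syn-hydrometalation of an alkyne. It sets out from 4 and comes back at 5. Corey–Fuchs reaction of 4 (CBr4, PPh3, CH2Cl2, 0 °C) gives (3E)-1,1-dibromododeca-1,3-diene F3. n-BuLi (2.1 equiv, THF, −78 °C) then gives (3E)-dodec-3-en-1-yne F4. Hydrozirconation of the terminal alkyne with Cp2Zr(H)Cl (THF, 23 °C) followed by I2 (0 °C) gives 5 with the 1E geometry.

- **Step 3 (Negishi coupling).** The risks are sluggish zinc insertion or side reactions of the keto-organozinc. The fallback masks the ketone and uses a harder nucleophile. It sets out from 3 and comes back at 7. Ketalisation of 3 (ethane-1,2-diol, cat. TsOH, benzene, reflux) gives 2-(5-iodopentyl)-2-methyl-1,3-dioxolane F5. Mg in THF converts it into [5-(2-methyl-1,3-dioxolan-2-yl)pentyl]magnesium iodide F6. Pd(PPh3)4-catalysed coupling of F6 with 5 (THF, 0 → 23 °C) gives 2-[(6E,8E)-heptadeca-6,8-dien-1-yl]-2-methyl-1,3-dioxolane F7. Treatment with 1 M HCl/THF releases 7.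

## Further compounds

F1 | step 5 | trimethyl{[(8E,10E)-nonadeca-1,8,10-trien-2-yl]oxy}silane | C=C(O[Si](C)(C)C)CCCCC/C=C/C=C/CCCCCCCC
F2 | step 5 | (2R)-5-oxooxolane-2-carbonyl chloride | ClC(=O)[C@H]1CCC(=O)O1
F3 | step 2 | (3E)-1,1-dibromododeca-1,3-diene | CCCCCCCC/C=C/C=C(Br)Br
F4 | step 2 | (3E)-dodec-3-en-1-yne | CCCCCCCC/C=C/C#C
F5 | step 3 | 2-(5-iodopentyl)-2-methyl-1,3-dioxolane | CC1(CCCCCI)OCCO1
F6 | step 3 | [5-(2-methyl-1,3-dioxolan-2-yl)pentyl]magnesium iodide | CC1(CCCCC[Mg]I)OCCO1
F7 | step 3 | 2-[(6E,8E)-heptadeca-6,8-dien-1-yl]-2-methyl-1,3-dioxolane | CCCCCCCC/C=C/C=C/CCCCCC1(C)OCCO1
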